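**Plan**

- The target is two identical 2,4,5-trimethoxyphenyl rings, one carrying the benzylic C3(H)–CH3 unit and the other the C1(OH)–C2H2 unit. It is therefore the formal hydrate of a head-to-tail dimer of 2,4,5-trimethoxystyrene, with benzylic C3 of one vinylarene bonded to terminal C2 of the other.
- Retrosynthesis: cut C1–O first (back to the (E)-C1=C2 alkene 5), then the C2–C3 bond (back to styrene 2 and (E)-β-bromostyrene 4).
- Forward: Wittig methylenation gives 2 and bromodecarboxylation gives 4. A dual Cu–H/Pd hydroalkenylation joins them at C2–C3. Cu–H hydroboration with oxidation then places OH on C1. No ring is formed.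
- Stereochemistry: both centres come from face-selective syn addition of a DTBM-SEGPHOS-bound Cu–H across an aryl-conjugated C=C (C3 in step 3, C1 in step 4), each passed on with retention.
- Styrene 2 and the final 2,4-dimethoxybenzylic carbinol ionise easily, so steps 3 and 4 and all work-ups are kept neutral or basic.

Key step: step 3

Assumption: the hand of DTBM-SEGPHOS is written as (S) for both Cu–H steps on the premise that this ligand hand shows the required facial preference in hydrocupration of vinylarenes and that the Cu–C bond is transferred with retention. If the Cu-to-Pd transfer proves invertive, the (R)-ligand is used in step 3.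

**Step 1**
Reactants: 1 2,4,5-trimethoxybenzaldehyde
Product: 2 2,4,5-trimethoxystyrene (1-ethenyl-2,4,5-trimethoxybenzene)
Conditions: Ph3PCH3Br, KOtBu, THF, 0 °C to rt; product stored cold over a trace of base
Reagents that add atoms: methyltriphenylphosphonium bromide, C[P+](c1ccccc1)(c1ccccc1)c1ccccc1.[Br-]
Why: Wittig methylenation of a non-enolisable, electron-rich aryl aldehyde with the unstabilised ylide is reliable, the basic medium avoids acid-triggered cationic dimerisation of the styrene, and no stereocentre is formed.

**Step 2**
Reactants: 3 (E)-2,4,5-trimethoxycinnamic acid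
Product: 4 1-[(E)-2-bromoethenyl]-2,4,5-trimethoxybenzene
Conditions: NBS (1.0 equiv), LiOAc (10 mol %), MeCN–H2O 97:3, rt, dark
Reagents that add atoms: N-bromosuccinimide, O=C1CCC(=O)N1Br
Why: In this catalytic Hunsdiecker-type bromodecarboxylation, Br+ adds to the carboxyl-bearing alkene carbon and the benzylic cation (stabilised by the 2- and 4-methoxy groups) loses CO2 to give the thermodynamically preferred (E)-bromoalkene; no stereocentre is formed.

**Step 3**
Reactants: 2 2,4,5-trimethoxystyrene (1.5 equiv); 4 1-[(E)-2-bromoethenyl]-2,4,5-trimethoxybenzene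
Product: 5 (S,E)-1,3-bis(2,4,5-trimethoxyphenyl)but-1-ene
Conditions: Cu(OAc)2 (5 mol %), (S)-DTBM-SEGPHOS (5.5 mol %), [Pd(cinnamyl)Cl]2 (2.5 mol %), BrettPhos (5.5 mol %), Ph2MeSiH (1.5 equiv), NaOTMS (2 equiv), THF, rt
Reagents that add atoms: none
Why: Ligand-bound Cu–H (from Cu(OAc)2, the bisphosphine, silane and NaOTMS) adds syn and Markovnikov across the vinyl group of 2 to give a configurationally defined benzylic copper, while Pd(0)/BrettPhos inserts into the C–Br bond of 4 with retention of the E geometry; stereospecific Cu-to-Pd transmetalation and reductive elimination then form the C(sp3)–C(sp2) bond between benzylic C3 and alkenyl C2, and NaOTMS with silane turns the copper bromide back into Cu–H. The closest known reaction type is the dual copper hydride/palladium enantioselective Markovnikov hydroalkenylation (and hydroarylation) of vinylarenes with C(sp2) electrophiles. No ring is closed. The C3 stereocentre is controlled by the chiral bisphosphine on copper in the enantio-determining hydrocupration, which differentiates the two faces of the aryl-conjugated alkene. The step needs regioselectivity (Cu on the benzylic carbon, secured by conjugation of the vinyl group with the electron-rich ring) and chemoselectivity for the monosubstituted alkene of 2 over the 1,2-disubstituted alkenes of 4 and 5 (secured by their slower hydrocupration, by the excess of 2 and by limiting the silane). The basic medium shuts off the acid-catalysed racemic head-to-tail dimerisation of 2, and any hydrodebromination of 4 merely returns 2 because both partners carry the same arene.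

**Step 4**
Reactants: 5 (S,E)-1,3-bis(2,4,5-trimethoxyphenyl)but-1-ene
Product: 7 (1R,3S)-1,3-bis(2,4,5-trimethoxyphenyl)butan-1-ol, via benzylic pinacol boronate 6 (not isolated)
Conditions: CuCl (5 mol %), (S)-DTBM-SEGPHOS (5.5 mol %), NaOtBu (10 mol %), HBpin (1.5 equiv), toluene, rt to 40 °C; then aq NaOH, H2O2, THF, 0 °C to rt; basic work-up, Et3N-deactivated silica
Reagents that add atoms: pinacolborane, CC1(C)OBOC1(C)C (boron and pinacolate, held only in 6); hydrogen peroxide, OO (the hydroxyl oxygen of 7)
Why: In this Cu–H-catalysed Markovnikov hydroboration of a β-substituted vinylarene followed by boronate oxidation, the ligand-bound Cu–H adds syn across C1=C2 with Cu on the aryl-bearing C1 (face chosen by the ligand and expected to override the C3 centre), and both the σ-bond metathesis with HBpin and the peroxide 1,2-shift go with retention, so C1 should be set as R while C3 is untouched.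

**Compound list**

1 | 2,4,5-trimethoxybenzaldehyde | COc1cc(OC)c(C=O)cc1OC | starting material
2 | 2,4,5-trimethoxystyrene (1-ethenyl-2,4,5-trimethoxybenzene) | C=Cc1cc(OC)c(OC)cc1OC | intermediate
3 | (E)-3-(2,4,5-trimethoxyphenyl)prop-2-enoic acid (2,4,5-trimethoxycinnamic acid) | COc1cc(OC)c(/C=C/C(=O)O)cc1OC | starting material
4 | 1-[(E)-2-bromoethenyl]-2,4,5-trimethoxybenzene | COc1cc(OC)c(/C=C/Br)cc1OC | intermediate
5 | (S,E)-1,3-bis(2,4,5-trimethoxyphenyl)but-1-ene | COc1cc(OC)c(/C=C/[C@H](C)c2cc(OC)c(OC)cc2OC)cc1OC | intermediate
6 | 2-[(1R,3S)-1,3-bis(2,4,5-trimethoxyphenyl)butyl]-4,4,5,5-tetramethyl-1,3,2-dioxaborolane | COc1cc(OC)c([C@H](B2OC(C)(C)C(C)(C)O2)C[C@H](C)c2cc(OC)c(OC)cc2OC)cc1OC | intermediate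
7 | (1R,3S)-1,3-bis(2,4,5-trimethoxyphenyl)butan-1-ol | COc1cc(OC)c([C@H](O)C[C@H](C)c2cc(OC)c(OC)cc2OC)cc1OC | target

**Count**

Total steps: 4. Longest linear sequence: 3 steps (step 1 or step 2, then steps 3 and 4).

**Steps most likely to fail**

Step 3. Three processes may interfere. Cu–H may hydrocuprate the bromoalkene, with loss of β-bromide. A palladium hydride may move the new double bond into conjugation with the C3 ring, which erases the stereocentre. The copper-to-palladium transfer may be incompletely stereospecific, which lowers the enantiomeric purity. The fallback separates stereocentre formation from C–C bond formation and uses a metal-free 1,2-metallate shift. It sets out from 2 and 4 and comes back at 5. Cu–H-catalysed Markovnikov hydroboration of 2 (CuCl, (S)-DTBM-SEGPHOS, NaOtBu, HBpin, toluene) should give (R)-4,4,5,5-tetramethyl-2-[1-(2,4,5-trimethoxyphenyl)ethyl]-1,3,2-dioxaborolane F1. Bromide 4 is converted with t-BuLi (Et2O, −78 °C) into the (E)-alkenyllithium, which adds to F1 to give the lithium alkenyl boronate complex F2. PhSeCl at −78 °C should trigger the anti 1,2-shift of the benzylic group, with retention at the migrating carbon, to the β-phenylselanyl boronate F3. mCPBA then oxidises selenium, and syn elimination of boron and selenoxide (the selenium variant of the Zweifel olefination) should give 5 with the E geometry.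

Step 4. Hydrocupration of the hindered, electron-rich 1,2-disubstituted alkene may be slow, and the existing C3 centre may oppose the ligand (mismatched double stereodifferentiation), which would lower the diastereoselectivity at C1. The fallback sets C1 by reagent-controlled ketone reduction. It sets out from 5 and comes back at 7. Mukaiyama-type hydration (Mn(dpm)3 cat., PhSiH3, O2, iPrOH, 0 °C) places oxygen on the benzylic C1 through the benzylic radical and should give (3S)-1,3-bis(2,4,5-trimethoxyphenyl)butan-1-ol as a C1-epimer mixture F4. Oxidation with MnO2 in CH2Cl2 gives (S)-1,3-bis(2,4,5-trimethoxyphenyl)butan-1-one F5. Corey–Bakshi–Shibata reduction ((S)-Me-CBS cat., BH3·SMe2, THF, −20 °C) should then deliver hydride to the face that gives the (R)-carbinol 7.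

Step 2. Electrophilic bromination of the very electron-rich ring, or further bromination of the product alkene, may compete with ipso attack and decarboxylation. The fallback builds the bromoalkene by carbonyl olefination. It sets out from 1 and comes back at 4. Corey–Fuchs dibromo-olefination of 1 (CBr4, PPh3, CH2Cl2, 0 °C) gives 1-(2,2-dibromoethenyl)-2,4,5-trimethoxybenzene F6. Hirao reduction (diethyl phosphite, Et3N, DMF, rt) should then remove one bromine to leave the (E)-bromoalkene 4.

**Further compounds**

F1 | step 3 | (R)-4,4,5,5-tetramethyl-2-[1-(2,4,5-trimethoxyphenyl)ethyl]-1,3,2-dioxaborolane | CC1(C)OB([C@H](C)c2cc(OC)c(OC)cc2OC)OC1(C)C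
F2 | step 3 | lithium [(E)-2-(2,4,5-trimethoxyphenyl)ethenyl][(R)-1-(2,4,5-trimethoxyphenyl)ethyl](pinacolato)borate | [Li+].COc1cc(OC)c(/C=C/[B-]2([C@H](C)c3cc(OC)c(OC)cc3OC)OC(C)(C)C(C)(C)O2)cc1OC
F3 | step 3 | 2-[(3S)-1-(phenylselanyl)-1,3-bis(2,4,5-trimethoxyphenyl)butan-2-yl]-4,4,5,5-tetramethyl-1,3,2-dioxaborolane (anti adduct across C1–C2; one of its two C1/C2 diastereomers drawn, both lead to 5) | COc1cc(OC)c([C@@H]([Se]c2ccccc2)[C@H](B2OC(C)(C)C(C)(C)O2)[C@H](C)c2cc(OC)c(OC)cc2OC)cc1OC
F4 | step 4 | (3S)-1,3-bis(2,4,5-trimethoxyphenyl)butan-1-ol, mixture of C1 epimers | COc1cc(OC)c(C(O)C[C@H](C)c2cc(OC)c(OC)cc2OC)cc1OC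
F5 | step 4 | (S)-1,3-bis(2,4,5-trimethoxyphenyl)butan-1-one | COc1cc(OC)c(C(=O)C[C@H](C)c2cc(OC)c(OC)cc2OC)cc1OC
F6 | step 2 | 1-(2,2-dibromoethenyl)-2,4,5-trimethoxybenzene | COc1cc(OC)c(C=C(Br)Br)cc1OC
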